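**Plan**

1. Retrosynthesis: the eight-membered oxocine ring is cut at two bonds at once, the aryl ether O–C(CH3)2 bond and the C2–C1' bond between ring C and ring B. This releases resorcinol (all of ring B) and a 3-prenylchromone with a methanesulfonyl leaving group at C2.
2. Enabling feature: in ring C, C2 is the beta carbon of the vinylogous ester O1–C2=C3–C4=O and C3 carries the CH2–CH2–C(CH3)2 chain, so C2 and the C(CH3)2 carbon are a 1,5-bis-electrophile (vinylogous acyl carbon and tertiary carbocation). In ring B, C1'–C2'–O is the C4–C3–O unit of resorcinol, the C,O-1,3-bis-nucleophile of the Pechmann condensation. The oxocine (O, C(CH3)2, CH2, CH2, C3, C2, C1', C2') is their (5+3) adduct.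
3. The sulfonylchromone is cut at sulfur (oxidation, S-methylation), then at O1–C2 and C2–C3 (CS2 supplies C2), then at the CH2–CH2 bond of the side chain (enolate prenylation of 2',6'-dihydroxy-4'-methoxyacetophenone).
4. Forward: ring A is bought, the side chain is joined first, ring C is closed with CS2, the sulfur is methylated and oxidised, and then ring B is attached and the oxocine ring closed in one acid-mediated operation with unprotected resorcinol.
5. Stereochemistry: the target has no stereocentre and no stereogenic double bond, so nothing has to be set; the prenyl double bond is consumed in the last step.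

Key step: step 5

Remark on the chemistry: the C2–C1' axis inside the flexible oxocine ring is assumed to be configurationally labile, so the target is treated as a single achiral compound.

**Route**

Step 1
Reactants: 1 1-(2,6-dihydroxy-4-methoxyphenyl)ethan-1-one (2',6'-dihydroxy-4'-methoxyacetophenone); 2 1-bromo-3-methylbut-2-ene (prenyl bromide)
Product: 3 1-(2,6-dihydroxy-4-methoxyphenyl)-5-methylhex-4-en-1-one
Conditions: LiN(SiMe3)2 (3.3 equiv), THF/DMPU, −78 to −20 °C; then 2 (1.05 equiv), −78 to 0 °C; aq NH4Cl
Reagents that add atoms: none
Why: Polyanion (trianion) C-alkylation of a ketone enolate: both phenols are deprotonated first and their lithium phenoxides are poor nucleophiles at low temperature, so the terminal enolate carbon should attack the primary allylic bromide by SN2 and the prenyl group should arrive unrearranged.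

Step 2
Reactants: 3 1-(2,6-dihydroxy-4-methoxyphenyl)-5-methylhex-4-en-1-one; 4 carbon disulfide
Product: 6 4,5-dihydroxy-7-methoxy-3-(3-methylbut-2-en-1-yl)-2H-chromene-2-thione, via beta-keto dithioic acid 5 (not isolated)
Conditions: 4 (1.5 equiv), KOtBu (4.5 equiv), THF, 0 °C to rt; then 1 M HCl, 0 °C
Reagents that add atoms: none
Why: Claisen-type C-thioacylation of the ketone enolate with CS2 gives the beta-keto dithioic acid, whose thiocarbonyl carbon is attacked by an ortho phenol with loss of H2S to close ring C (the 4-hydroxydithiocoumarin synthesis from 2'-hydroxyaryl ketones); the two ortho phenols are equivalent, so either closure gives the same product and the other remains as the later 5-OH.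

Step 3
Reactants: 6 4,5-dihydroxy-7-methoxy-3-(3-methylbut-2-en-1-yl)-2H-chromene-2-thione
Product: 7 5-hydroxy-7-methoxy-3-(3-methylbut-2-en-1-yl)-2-(methylsulfanyl)-4H-chromen-4-one
Conditions: MeI (1.1 equiv), K2CO3 (1.1 equiv), acetone, 0 °C to rt
Reagents that add atoms: iodomethane, CI
Why: Chemoselective SN2 S-methylation of the soft thione/thiolate sulfur fixes the 4-oxo (chromone) tautomer, while the 5-OH, hydrogen-bonded to the C4 carbonyl, should not be methylated by one equivalent of MeI under mild carbonate conditions.

Step 4
Reactants: 7 5-hydroxy-7-methoxy-3-(3-methylbut-2-en-1-yl)-2-(methylsulfanyl)-4H-chromen-4-one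
Product: 8 5-hydroxy-2-(methanesulfonyl)-7-methoxy-3-(3-methylbut-2-en-1-yl)-4H-chromen-4-one
Conditions: (NH4)6Mo7O24·4H2O (10 mol%), 30% aq H2O2 (4 equiv), EtOH, 0 °C to rt
Reagents that add atoms: hydrogen peroxide, OO
Why: Molybdate-catalysed peroxide oxidation of a sulfide to the sulfone, the method used for heteroaryl sulfides that carry trisubstituted alkenes (Julia–Kocienski sulfone preparations), in which the peroxomolybdate should transfer oxygen to sulfur much faster than to the isolated prenyl double bond.

Step 5
Reactants: 8 5-hydroxy-2-(methanesulfonyl)-7-methoxy-3-(3-methylbut-2-en-1-yl)-4H-chromen-4-one; 9 benzene-1,3-diol (resorcinol)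
Product: 11 cyclointegrin, via integrin 10 (not isolated)
Conditions: 9 (1.2 equiv), TfOH (0.3 equiv), anhydrous HFIP/CH2Cl2 (1:4), −20 °C to rt, one flask; aq NaHCO3
Reagents that add atoms: none
Why: Proposed new method: protonation of the C4 carbonyl of 8 (far more basic than the alkene) should give a 4-hydroxy-2-sulfonylbenzopyrylium ion that C4 of resorcinol attacks at C2 in a Friedel–Crafts addition–elimination, expelling methanesulfinic acid and forming the C2–C1' bond of integrin 10; on warming, the same acid should protonate the prenyl double bond of 10 in the Markovnikov sense and the 2'-OH, now held beside the chain, should capture the tertiary cation to form the O–C(CH3)2 bond. The closest known reaction types are the Pechmann condensation (resorcinol reacting through C4 and the neighbouring OH with a bis-electrophile), the ipso-substitution of 2-sulfonylchromones by nucleophiles, and the acid-catalysed cyclisation of ortho-prenylphenols to chromans; new are their combination into a (5+3) annulation on a chromone and the ring size. The only ring closed is the eight-membered oxocine, by intramolecular 8-endo-trig Markovnikov hydroalkoxylation (SN1-type capture of the tertiary cation by the phenol oxygen). No stereocentre is created. Three selectivities are needed: C- over O-attack of resorcinol at C2 (O-arylation is a reversible vinylogous ester exchange under acid and should drain to the C-aryl product), C4 over C2 of resorcinol (sterics, as in resorcinol Friedel–Crafts reactions; C4 and C6 are equivalent), and substitution at C2 before ionisation of the side chain (secured by the temperature ramp and the basicity gap between carbonyl and alkene; in 10 the cation has no nucleophilic carbon within reach because C6' is meta to both oxygens, so it can only revert to alkene or close the ether). Water is excluded because it would hydrolyse the sulfone to the 4-hydroxycoumarin, and the closure is run at or below rt because the medium-ring ether forms reversibly.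

**Compound list**

1 | 1-(2,6-dihydroxy-4-methoxyphenyl)ethan-1-one (2',6'-dihydroxy-4'-methoxyacetophenone) | CC(=O)c1c(O)cc(OC)cc1O | starting material
2 | 1-bromo-3-methylbut-2-ene (prenyl bromide) | CC(C)=CCBr | starting material
3 | 1-(2,6-dihydroxy-4-methoxyphenyl)-5-methylhex-4-en-1-one | COc1cc(O)c(C(=O)CCC=C(C)C)c(O)c1 | intermediate
4 | carbon disulfide | S=C=S | starting material
5 | 2-(2,6-dihydroxy-4-methoxybenzoyl)-5-methylhex-4-enedithioic acid (beta-keto dithioic acid, racemic and enolisable, not isolated) | COc1cc(O)c(C(=O)C(CC=C(C)C)C(=S)S)c(O)c1 | intermediate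
6 | 4,5-dihydroxy-7-methoxy-3-(3-methylbut-2-en-1-yl)-2H-chromene-2-thione | COc1cc(O)c2c(O)c(CC=C(C)C)c(=S)oc2c1 | intermediate
7 | 5-hydroxy-7-methoxy-3-(3-methylbut-2-en-1-yl)-2-(methylsulfanyl)-4H-chromen-4-one | COc1cc(O)c2c(=O)c(CC=C(C)C)c(SC)oc2c1 | intermediate
8 | 5-hydroxy-2-(methanesulfonyl)-7-methoxy-3-(3-methylbut-2-en-1-yl)-4H-chromen-4-one | COc1cc(O)c2c(=O)c(CC=C(C)C)c(S(C)(=O)=O)oc2c1 | intermediate
9 | benzene-1,3-diol (resorcinol) | Oc1cccc(O)c1 | starting material
10 | integrin, 2-(2,4-dihydroxyphenyl)-5-hydroxy-7-methoxy-3-(3-methylbut-2-en-1-yl)-4H-chromen-4-one (not isolated) | COc1cc(O)c2c(=O)c(CC=C(C)C)c(-c3ccc(O)cc3O)oc2c1 | intermediate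
11 | cyclointegrin, the 5,4'-dihydroxy-7-methoxyflavone in which C3 and the 2'-oxygen are bridged by CH2–CH2–C(CH3)2 (eight-membered oxocine ring) | COc1cc(O)c2c(=O)c3c(oc2c1)-c1ccc(O)cc1OC(C)(C)CC3 | target

**Summary**

Total step count: 5. Longest linear sequence: 5 steps (from 1).

Steps most likely to fail:

Step 5 (proposed new method). The side chain may ionise before substitution at the hindered C2 is complete, so that the tertiary cation alkylates resorcinol at carbon; substitution at C2 may be slow next to the 3-substituent; and the medium-ring ether closure may stop short of completion because it is reversible. Fallback with known chemistry, setting out from 7: Liebeskind–Srogl cross-coupling of the methylsulfanyl group with [2,4-bis(methoxymethoxy)phenyl]boronic acid F1 (Pd2(dba)3, tri(2-furyl)phosphine, copper thiophene-2-carboxylate C5H3CuO2S, THF, 50 °C) should give 2-[2,4-bis(methoxymethoxy)phenyl]-5-hydroxy-7-methoxy-3-(3-methylbut-2-en-1-yl)-4H-chromen-4-one F2 under non-acidic conditions. HCl in MeOH at rt should then remove both methoxymethyl groups, and the fallback comes back to the route at 10. Isolated 10 is closed to 11 by acid-catalysed phenol–prenyl cyclisation (TfOH cat., CH2Cl2, 0 °C), where the acid meets only the intramolecular nucleophile.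

Step 4. Oxygen transfer to the electron-rich prenyl double bond may compete with the second oxidation of the deactivated sulfur, and the alcohol solvent may displace the sulfone at C2. Fallback, setting out from 7: the double bond is masked as its Markovnikov hydrochloride (4 M HCl in dioxane, CH2Cl2, 0 °C) to give 3-(3-chloro-3-methylbutyl)-5-hydroxy-7-methoxy-2-(methylsulfanyl)-4H-chromen-4-one F3. This is oxidised in a non-nucleophilic solvent (mCPBA, 2.2 equiv, CH2Cl2, 0 °C to rt) to 3-(3-chloro-3-methylbutyl)-5-hydroxy-2-(methanesulfonyl)-7-methoxy-4H-chromen-4-one F4. F4 replaces 8 under the conditions of step 5: substitution at C2 by resorcinol should give 3-(3-chloro-3-methylbutyl)-2-(2,4-dihydroxyphenyl)-5-hydroxy-7-methoxy-4H-chromen-4-one F5 (not isolated), whose tertiary chloride ionises (SN1) in place of the protonated alkene and is captured by the 2'-OH. The fallback comes back to the route at 11.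

Step 1. The polyanion may be alkylated at a phenoxide oxygen or at a ring carbon of the phloroglucinol-type nucleus, enolisation may be incomplete, or proton transfer may lead to double alkylation. Fallback, setting out from 1: both phenols are protected (NaH, chloromethyl methyl ether, DMF, 0 °C) to give 1-[4-methoxy-2,6-bis(methoxymethoxy)phenyl]ethan-1-one F6. Its simple lithium enolate (LiN(SiMe3)2, 1.1 equiv, THF, −78 °C) is alkylated with 2 to give 1-[4-methoxy-2,6-bis(methoxymethoxy)phenyl]-5-methylhex-4-en-1-one F7. HCl in MeOH at rt removes the protecting groups, and the fallback comes back to the route at 3.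

Further compounds
F1 | step 5 | [2,4-bis(methoxymethoxy)phenyl]boronic acid | COCOc1ccc(B(O)O)c(OCOC)c1
F2 | step 5 | 2-[2,4-bis(methoxymethoxy)phenyl]-5-hydroxy-7-methoxy-3-(3-methylbut-2-en-1-yl)-4H-chromen-4-one | COCOc1ccc(-c2oc3cc(OC)cc(O)c3c(=O)c2CC=C(C)C)c(OCOC)c1
F3 | step 4 | 3-(3-chloro-3-methylbutyl)-5-hydroxy-7-methoxy-2-(methylsulfanyl)-4H-chromen-4-one | COc1cc(O)c2c(=O)c(CCC(C)(C)Cl)c(SC)oc2c1
F4 | step 4 | 3-(3-chloro-3-methylbutyl)-5-hydroxy-2-(methanesulfonyl)-7-methoxy-4H-chromen-4-one | COc1cc(O)c2c(=O)c(CCC(C)(C)Cl)c(S(C)(=O)=O)oc2c1
F5 | step 4 | 3-(3-chloro-3-methylbutyl)-2-(2,4-dihydroxyphenyl)-5-hydroxy-7-methoxy-4H-chromen-4-one | COc1cc(O)c2c(=O)c(CCC(C)(C)Cl)c(-c3ccc(O)cc3O)oc2c1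
F6 | step 1 | 1-[4-methoxy-2,6-bis(methoxymethoxy)phenyl]ethan-1-one | COCOc1cc(OC)cc(OCOC)c1C(C)=O
F7 | step 1 | 1-[4-methoxy-2,6-bis(methoxymethoxy)phenyl]-5-methylhex-4-en-1-one | COCOc1cc(OC)cc(OCOC)c1C(=O)CCC=C(C)C
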